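**Plan**

- Numbering: each ring is N1, C2 (CH3), C3 (OH), C4, C5, C6. The chain carbons c1–c23 run from C6 of ring A to C6 of ring B, and the enal is c12H=c13(CHO).
- Cuts, in retrosynthetic order: (a) the enal back to a symmetric c12 ketone plus one formyl carbon (reductive 1,3-carbonyl transposition); (b) C4–C5 of both rings (hydrogenation, ring-closing metathesis); (c) N1–C6 of both rings; (d) C3–C4 of the amine piece, the alkyne–CH2 bonds of the core and the c12 ketone, which is assembled from two C12 acid chlorides.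
- Enabling feature: in each piperidine, C6 is a stereocentre bonded to N1, to ring carbon C5 and to an eleven-CH2 arm, and N1 also carries the alanine-type C2. With C5 opened to a vinyl group, N1–C6 is the branched position of a linear allylic carbonate, so both bonds can be made by asymmetric allylic amination of one bis(allylic carbonate).
- Forward: the amine (N1, C2–C5) and the C29 ketal core are made separately. The chain is joined to both amines first (two N1–C6 bonds, no ring), then rings A and B close together at C4=C5, are hydrogenated, and the central ketone is converted into the enal last.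
- Stereochemistry: C2 from L-alanine, C3 from chelation-controlled vinyl addition, C6 from the chiral iridium–phosphoramidite catalyst, E-enal by thermodynamic control.

Key step: step 10

Assumption: the (Sa,Sc,Sc) enantiomer of O,O'-(1,1'-binaphthalene-2,2'-diyl) N,N-bis(1-phenylethyl)phosphoramidite (ligand PA) is taken to deliver nitrogen to the allyl face that gives R at an alkyl-substituted terminus; if the sense proves opposite, the mirror-image ligand is used with no other change.

**Route**

Step 1
Reactants: 1 N-Boc-L-alaninal; 2 vinylmagnesium bromide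
Product: 3 tert-butyl N-[(2S,3S)-3-hydroxypent-4-en-2-yl]carbamate (syn isomer)
Conditions: CH2=CHMgBr (3 equiv), THF, −78 → −20 °C; sat. aq. NH4Cl; chromatography to remove the anti epimer
Reagents that add atoms: none
Why: Grignard 1,2-addition under chelation control, in which the first equivalent deprotonates the carbamate, the magnesium amidate binds the aldehyde oxygen and vinyl attack past H rather than CH3 should favour the syn (3S) carbinol, C2 being carried over from L-alanine.

Step 2
Reactants: 3 tert-butyl N-[(2S,3S)-3-hydroxypent-4-en-2-yl]carbamate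
Product: 4 tert-butyl N-[(2S,3S)-3-(tert-butyldimethylsilyloxy)pent-4-en-2-yl]carbamate
Conditions: TBSCl, imidazole, DMF, rt
Reagents that add atoms: tert-butyldimethylsilyl chloride, CC(C)(C)[Si](C)(C)Cl
Why: Standard silyl ether formation at a secondary allylic alcohol, with the carbamate N–H left untouched.

Step 3
Reactants: 4 tert-butyl N-[(2S,3S)-3-(tert-butyldimethylsilyloxy)pent-4-en-2-yl]carbamate
Product: 6 (2S,3S)-3-(tert-butyldimethylsilyloxy)pent-4-en-2-amine, via trimethylsilyl carbamate 5 (not isolated)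
Conditions: TMSOTf (1.5 equiv), 2,6-lutidine (2 equiv), CH2Cl2, 0 °C; then MeOH
Reagents that add atoms: none
Why: Silyl triflate-mediated Boc cleavage (loss of isobutene to the silyl carbamate, then methanolysis and decarboxylation) is non-protic, so the TBS ether and both stereocentres should be unaffected.

Step 4
Reactants: 7 12-bromododecanoic acid
Product: 8 12-bromododecanoyl chloride
Conditions: (COCl)2, DMF (cat.), CH2Cl2, 0 °C → rt
Reagents that add atoms: oxalyl chloride, ClC(=O)C(Cl)=O
Why: Acid chloride formation through the chloroiminium intermediate, to which the primary bromide is inert.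

Step 5
Reactants: 8 12-bromododecanoyl chloride (two molecules are joined)
Product: 12 1,23-dibromotricosan-12-one, via alkylketene 9 (not isolated), via ketene dimer 10 (not isolated), via β-keto acid 11 (not isolated)
Conditions: Et3N (1.05 equiv per acid chloride), Et2O, 0 °C → rt; filter, concentrate; then AcOH/48% aq. HBr, 100 °C
Reagents that add atoms: 12-bromododecanoyl chloride (the second molecule of 8), ClC(=O)CCCCCCCCCCCBr
Why: Ketene-dimer ketonisation joins two molecules of 8: dehydrochlorination gives ketene 9, two ketenes combine by [2+2] dimerisation to the alkylidene β-lactone 10, and acid hydrolysis followed by decarboxylation of β-keto acid 11 leaves the symmetric C23 ketone (the classical way from a fatty acid chloride to its ketone), with HBr as the acid keeping both primary bromides in place.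

Step 6
Reactants: 12 1,23-dibromotricosan-12-one
Product: 13 2,2-bis(11-bromoundecyl)-1,3-dioxolane
Conditions: HOCH2CH2OH, p-TsOH·H2O (cat.), toluene, reflux, Dean–Stark trap
Reagents that add atoms: ethylene glycol, OCCO
Why: Acid-catalysed ketalisation with azeotropic removal of water protects the ketone against the acetylide and hydride reagents that follow.

Step 7
Reactants: 13 2,2-bis(11-bromoundecyl)-1,3-dioxolane; 14 propargyl alcohol
Product: 16 14,14'-(1,3-dioxolane-2,2-diyl)bis(tetradec-2-yn-1-ol), via dilithiated propargyl alcohol 15 (not isolated)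
Conditions: 14 (6 equiv), n-BuLi (12 equiv), THF/DMPU, −78 → 0 °C; then 13, 0 °C → rt; aq. NH4Cl
Reagents that add atoms: none
Why: SN2 alkylation of the C,O-dianion at its acetylide carbon by both primary bromides, the alkoxide being the poorer nucleophile and the ketal being base-stable.

Step 8
Reactants: 16 14,14'-(1,3-dioxolane-2,2-diyl)bis(tetradec-2-yn-1-ol)
Product: 17 (2E,2'E)-14,14'-(1,3-dioxolane-2,2-diyl)bis(tetradec-2-en-1-ol)
Conditions: LiAlH4, THF, reflux; aq. NaOH work-up
Reagents that add atoms: none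
Why: Alkoxide-directed trans-hydroalumination of propargylic alcohols gives only the (E)-allylic alcohols after protonolysis, which fixes the alkene geometry that the amination needs.

Step 9
Reactants: 17 (2E,2'E)-14,14'-(1,3-dioxolane-2,2-diyl)bis(tetradec-2-en-1-ol)
Product: 18 ketal-linked bis[(E)-allylic methyl carbonate], (1,3-dioxolane-2,2-diyl)bis[(2E)-tetradec-2-ene-14,1-diyl] dimethyl dicarbonate
Conditions: ClCO2Me, pyridine, CH2Cl2, 0 °C
Reagents that add atoms: methyl chloroformate, COC(Cl)=O
Why: Acylation of the primary allylic alcohols gives the methyl carbonates, the standard leaving group for iridium-catalysed allylic substitution.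

Step 10
Reactants: 18 ketal-linked bis[(E)-allylic methyl carbonate]; 6 (2S,3S)-3-(tert-butyldimethylsilyloxy)pent-4-en-2-amine
Product: 19 2,2-bis{(12R)-12-[(2S,3S)-3-(tert-butyldimethylsilyloxy)pent-4-en-2-ylamino]tetradec-13-en-1-yl}-1,3-dioxolane (bis(secondary amine) tetraene)
Conditions: [Ir(cod)Cl]2 (4 mol%), (Sa,Sc,Sc)-PA (8 mol%), 1,5,7-triazabicyclo[4.4.0]dec-5-ene (16 mol%), THF, rt, 1 h; then 18 (1 equiv), 6 (3 equiv), 50 °C
Reagents that add atoms: none
Why: Base-induced cyclometalation of the phosphoramidite gives the active monovalent-iridium metallacycle, which ionises each (E)-allylic carbonate, with loss of CO2 and methoxide, to a trivalent-iridium π-allyl species; amine 6 then attacks the alkyl-substituted allyl terminus from the face opposite the metal, forming N1–C6 and releasing the catalyst. The closest known reaction type is the iridium–phosphoramidite-catalysed branched-selective asymmetric allylic amination of linear allylic carbonates with primary amines. The step closes no ring; it forms two N–C bonds and two stereocentres. Each new C6 centre (R) is set by the ligand, which fixes the allyl face that is bound, so the same sense is expected at both identical, remote termini and the C2/C3 centres of the amine are not relied on. The step needs branched over linear regioselectivity, monoallylation at nitrogen and reaction at both ends: the first is inherent to the metallacyclic catalyst with E-carbonates (geometry from step 8), the second follows because the doubly α-branched secondary amine product is too hindered to react again, and the third is driven by excess 6 and irreversible loss of CO2. A product with one wrong C6 configuration is a diastereomer and should be removable by chromatography.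

Step 11
Reactants: 19 bis(secondary amine) tetraene
Product: 22 2,2-bis{11-[(2S,3S,6R)-3-(tert-butyldimethylsilyloxy)-2-methyl-1,2,3,6-tetrahydropyridin-6-yl]undecyl}-1,3-dioxolane, via tetraene bis-hydrochloride 20 (not isolated), via ring-closed bis-hydrochloride 21 (not isolated)
Conditions: HCl (2 M in Et2O, 2.1 equiv), CH2Cl2, rt; second-generation Grubbs catalyst RuCl2(=CHPh)(PCy3)(H2IMes) (10 mol%), CH2Cl2 (5 mM), 40 °C; 1 M aq. NaOH wash
Reagents that add atoms: none
Why: Double ring-closing metathesis joins the C3 vinyl and the C6 vinyl of each half into C4=C5 with loss of ethene, six-membered closure outrunning cross-metathesis at high dilution, while protonation keeps the basic nitrogen atoms off ruthenium and no stereocentre is involved.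

Step 12
Reactants: 22 ketal-linked bis(tetrahydropyridine)
Product: 23 2,2-bis{11-[(2S,3S,6R)-3-(tert-butyldimethylsilyloxy)-2-methylpiperidin-6-yl]undecyl}-1,3-dioxolane
Conditions: H2 (1 atm), PtO2 (5 mol%), EtOAc, rt
Reagents that add atoms: none
Why: Catalytic hydrogenation of the cis-disubstituted ring alkenes creates no new stereocentre, and platinum is preferred to palladium to limit double-bond migration and allylic hydrogenolysis at C3 and C6.

Step 13
Reactants: 23 ketal-linked bis(piperidine)
Product: 24 2,2-bis{11-[(2S,3S,6R)-1-(tert-butoxycarbonyl)-3-(tert-butyldimethylsilyloxy)-2-methylpiperidin-6-yl]undecyl}-1,3-dioxolane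
Conditions: Boc2O (6 equiv), Et3N, 1,4-dioxane, 80 °C
Reagents that add atoms: di-tert-butyl dicarbonate, CC(C)(C)OC(=O)OC(=O)OC(C)(C)C
Why: Carbamate formation on a 2,6-disubstituted piperidine is slow but standard with heat and excess anhydride, and it shields nitrogen from ethyl formate and from the β-keto aldehyde in steps 15–17.

Step 14
Reactants: 24 bis(N-Boc piperidine) ketal
Product: 25 1,23-bis[(2S,3S,6R)-1-(tert-butoxycarbonyl)-3-(tert-butyldimethylsilyloxy)-2-methylpiperidin-6-yl]tricosan-12-one
Conditions: pyridinium p-toluenesulfonate (0.3 equiv), acetone/H2O (10:1), reflux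
Reagents that add atoms: water, O
Why: Mild acid-catalysed hydrolysis of the dioxolane in wet acetone frees the ketone under conditions that Boc carbamates and secondary TBS ethers tolerate.

Step 15
Reactants: 25 symmetric c12 ketone
Product: 26 13-(hydroxymethylene) derivative of ketone 25 (β-keto aldehyde, enol form)
Conditions: NaH (4 equiv), HCO2Et (10 equiv), EtOH (cat.), THF, 0 °C → rt; AcOH quench
Reagents that add atoms: ethyl formate, CCOC=O
Why: Crossed Claisen condensation of the ketone enolate with ethyl formate is driven by the stabilised β-keto aldehyde enolate, stops at monoformylation, and gives one constitutional isomer because c11 and c13 are equivalent.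

Step 16
Reactants: 26 13-(hydroxymethylene) ketone
Product: 27 13-(isopropoxymethylene) derivative of ketone 25 (vinylogous ester)
Conditions: 2-iodopropane (5 equiv), K2CO3 (3 equiv), acetone, reflux
Reagents that add atoms: 2-iodopropane, CC(C)I
Why: O-alkylation of the β-keto aldehyde enolate with a secondary iodide should occur at the less hindered, aldehyde-derived oxygen, the usual outcome for 2-hydroxymethylene ketones.

Step 17
Reactants: 27 13-(isopropoxymethylene) ketone
Product: 29 N,N'-di-Boc-O,O'-di-TBS enal (E)-c12H=c13(CHO), via reduced enol ether 28 (not isolated)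
Conditions: NaBH4, CeCl3·7H2O, MeOH/THF, −20 → 0 °C; then 0.5 M aq. HCl, THF, 0 °C → rt
Reagents that add atoms: water, O
Why: Luche 1,2-reduction of the vinylogous ester carbonyl followed by acid-induced loss of water through the alkoxy-stabilised allyl cation and hydrolysis (reductive 1,3-carbonyl transposition) places C=C at c12=c13 and CHO on c13, the enal settling in acid as the E isomer with the c11 chain trans to CHO.

Step 18
Reactants: 29 protected enal
Product: 30 CNP0177491.1 (target)
Conditions: TFA/H2O (9:1), 0 °C → rt; then aq. NaHCO3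
Reagents that add atoms: none
Why: Aqueous acidolysis removes both Boc carbamates and both secondary TBS ethers in one operation, the enal being acid-stable, the amines staying protonated until neutralisation, and no stereocentre being touched.

**Compound list**

1 | N-Boc-L-alaninal, tert-butyl N-[(2S)-1-oxopropan-2-yl]carbamate | C[C@H](NC(=O)OC(C)(C)C)C=O | starting material
2 | vinylmagnesium bromide | C=C[Mg]Br | starting material
3 | tert-butyl N-[(2S,3S)-3-hydroxypent-4-en-2-yl]carbamate | C[C@H](NC(=O)OC(C)(C)C)[C@@H](O)C=C | intermediate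
4 | tert-butyl N-[(2S,3S)-3-(tert-butyldimethylsilyloxy)pent-4-en-2-yl]carbamate | C[C@H](NC(=O)OC(C)(C)C)[C@@H](O[Si](C)(C)C(C)(C)C)C=C | intermediate
5 | trimethylsilyl N-[(2S,3S)-3-(tert-butyldimethylsilyloxy)pent-4-en-2-yl]carbamate | C[C@H](NC(=O)O[Si](C)(C)C)[C@@H](O[Si](C)(C)C(C)(C)C)C=C | intermediate (not isolated)
6 | (2S,3S)-3-(tert-butyldimethylsilyloxy)pent-4-en-2-amine | C[C@H](N)[C@@H](O[Si](C)(C)C(C)(C)C)C=C | intermediate
7 | 12-bromododecanoic acid | OC(=O)CCCCCCCCCCCBr | starting material
8 | 12-bromododecanoyl chloride | ClC(=O)CCCCCCCCCCCBr | intermediate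
9 | (10-bromodecyl)ketene, 12-bromododec-1-en-1-one | O=C=CCCCCCCCCCCBr | intermediate (not isolated)
10 | (Z)-3-(10-bromodecyl)-4-(11-bromoundecylidene)oxetan-2-one (racemic) | O=C1O/C(=C\CCCCCCCCCCBr)C1CCCCCCCCCCBr | intermediate (not isolated)
11 | 14-bromo-2-(10-bromodecyl)-3-oxotetradecanoic acid (racemic) | OC(=O)C(CCCCCCCCCCBr)C(=O)CCCCCCCCCCCBr | intermediate (not isolated)
12 | 1,23-dibromotricosan-12-one | BrCCCCCCCCCCCC(=O)CCCCCCCCCCCBr | intermediate
13 | 2,2-bis(11-bromoundecyl)-1,3-dioxolane | BrCCCCCCCCCCCC1(CCCCCCCCCCCBr)OCCO1 | intermediate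
14 | propargyl alcohol (prop-2-yn-1-ol) | C#CCO | starting material
15 | dilithiated propargyl alcohol, lithium 3-lithioprop-2-yn-1-olate | [Li]C#CCO[Li] | intermediate (not isolated)
16 | 14,14'-(1,3-dioxolane-2,2-diyl)bis(tetradec-2-yn-1-ol) | OCC#CCCCCCCCCCCCC1(CCCCCCCCCCCC#CCO)OCCO1 | intermediate
17 | (2E,2'E)-14,14'-(1,3-dioxolane-2,2-diyl)bis(tetradec-2-en-1-ol) | OC/C=C/CCCCCCCCCCCC1(CCCCCCCCCCC/C=C/CO)OCCO1 | intermediate
18 | ketal-linked bis[(E)-allylic methyl carbonate] | COC(=O)OC/C=C/CCCCCCCCCCCC1(CCCCCCCCCCC/C=C/COC(=O)OC)OCCO1 | intermediate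
19 | 2,2-bis{(12R)-12-[(2S,3S)-3-(tert-butyldimethylsilyloxy)pent-4-en-2-ylamino]tetradec-13-en-1-yl}-1,3-dioxolane | C[C@H](N[C@H](CCCCCCCCCCCC1(CCCCCCCCCCC[C@H](C=C)N[C@@H](C)[C@@H](O[Si](C)(C)C(C)(C)C)C=C)OCCO1)C=C)[C@@H](O[Si](C)(C)C(C)(C)C)C=C | intermediate
20 | bis-hydrochloride of 19 | C[C@H](N[C@H](CCCCCCCCCCCC1(CCCCCCCCCCC[C@H](C=C)N[C@@H](C)[C@@H](O[Si](C)(C)C(C)(C)C)C=C)OCCO1)C=C)[C@@H](O[Si](C)(C)C(C)(C)C)C=C.Cl.Cl | intermediate (not isolated)
21 | bis-hydrochloride of 22 | C[C@@H]1N[C@H](CCCCCCCCCCCC2(CCCCCCCCCCC[C@@H]3C=C[C@H](O[Si](C)(C)C(C)(C)C)[C@H](C)N3)OCCO2)C=C[C@@H]1O[Si](C)(C)C(C)(C)C.Cl.Cl | intermediate (not isolated)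
22 | 2,2-bis{11-[(2S,3S,6R)-3-(tert-butyldimethylsilyloxy)-2-methyl-1,2,3,6-tetrahydropyridin-6-yl]undecyl}-1,3-dioxolane | C[C@@H]1N[C@H](CCCCCCCCCCCC2(CCCCCCCCCCC[C@@H]3C=C[C@H](O[Si](C)(C)C(C)(C)C)[C@H](C)N3)OCCO2)C=C[C@@H]1O[Si](C)(C)C(C)(C)C | intermediate
23 | 2,2-bis{11-[(2S,3S,6R)-3-(tert-butyldimethylsilyloxy)-2-methylpiperidin-6-yl]undecyl}-1,3-dioxolane | C[C@@H]1N[C@H](CCCCCCCCCCCC2(CCCCCCCCCCC[C@@H]3CC[C@H](O[Si](C)(C)C(C)(C)C)[C@H](C)N3)OCCO2)CC[C@@H]1O[Si](C)(C)C(C)(C)C | intermediate
24 | 2,2-bis{11-[(2S,3S,6R)-1-(tert-butoxycarbonyl)-3-(tert-butyldimethylsilyloxy)-2-methylpiperidin-6-yl]undecyl}-1,3-dioxolane | C[C@@H]1N(C(=O)OC(C)(C)C)[C@H](CCCCCCCCCCCC2(CCCCCCCCCCC[C@@H]3CC[C@H](O[Si](C)(C)C(C)(C)C)[C@H](C)N3C(=O)OC(C)(C)C)OCCO2)CC[C@@H]1O[Si](C)(C)C(C)(C)C | intermediate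
25 | 1,23-bis[(2S,3S,6R)-1-(tert-butoxycarbonyl)-3-(tert-butyldimethylsilyloxy)-2-methylpiperidin-6-yl]tricosan-12-one | C[C@@H]1N(C(=O)OC(C)(C)C)[C@H](CCCCCCCCCCCC(=O)CCCCCCCCCCC[C@@H]2CC[C@H](O[Si](C)(C)C(C)(C)C)[C@H](C)N2C(=O)OC(C)(C)C)CC[C@@H]1O[Si](C)(C)C(C)(C)C | intermediate
26 | 13-(hydroxymethylene) derivative of 25 (enol geometry not fixed) | C[C@@H]1N(C(=O)OC(C)(C)C)[C@H](CCCCCCCCCCCC(=O)C(=CO)CCCCCCCCCC[C@@H]2CC[C@H](O[Si](C)(C)C(C)(C)C)[C@H](C)N2C(=O)OC(C)(C)C)CC[C@@H]1O[Si](C)(C)C(C)(C)C | intermediate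
27 | 13-(isopropoxymethylene) derivative of 25 (enol ether geometry not fixed) | C[C@@H]1N(C(=O)OC(C)(C)C)[C@H](CCCCCCCCCCCC(=O)C(=COC(C)C)CCCCCCCCCC[C@@H]2CC[C@H](O[Si](C)(C)C(C)(C)C)[C@H](C)N2C(=O)OC(C)(C)C)CC[C@@H]1O[Si](C)(C)C(C)(C)C | intermediate
28 | c12 alcohol from reduction of 27 (epimers at c12) | C[C@@H]1N(C(=O)OC(C)(C)C)[C@H](CCCCCCCCCCCC(O)C(=COC(C)C)CCCCCCCCCC[C@@H]2CC[C@H](O[Si](C)(C)C(C)(C)C)[C@H](C)N2C(=O)OC(C)(C)C)CC[C@@H]1O[Si](C)(C)C(C)(C)C | intermediate (not isolated)
29 | N,N'-di-Boc-O,O'-di-TBS derivative of the target enal | C[C@@H]1N(C(=O)OC(C)(C)C)[C@H](CCCCCCCCCCC/C=C(/C=O)CCCCCCCCCC[C@@H]2CC[C@H](O[Si](C)(C)C(C)(C)C)[C@H](C)N2C(=O)OC(C)(C)C)CC[C@@H]1O[Si](C)(C)C(C)(C)C | intermediate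
30 | CNP0177491.1 | C[C@@H]1N[C@H](CCCCCCCCCCC/C=C(/C=O)CCCCCCCCCC[C@@H]2CC[C@H](O)[C@H](C)N2)CC[C@@H]1O | target

**Step count and risks**

Total step count: 18. Longest linear sequence: 15 steps (steps 4–18, from 12-bromododecanoic acid). The amine branch adds steps 1–3.

Steps most likely to fail:

1. Step 10. The doubly hindered amine may attack the allyl intermediates slowly, so that the second amination stalls, linear product grows, or control at C6 drops in a mismatched pairing. The fallback makes N1–C6 by imine formation and sets C6 by hydrogenation; it sets out from dibromide 13 and carbamate 4 and returns at bis(piperidine) 23. Dibromide 13 is converted with Mg in THF into the bis-Grignard reagent F1, which adds to acrolein to give the bis(allylic alcohol) F2. Oxidation with MnO2 gives the bis(vinyl ketone) F3. Cross-metathesis with excess 4 (second-generation Hoveyda–Grubbs catalyst RuCl2(=CH-C6H4-2-OiPr)(H2IMes), CH2Cl2, 40 °C) gives the bis-(E)-enone F4, and H2 over Pd/C saturates it to the bis(keto carbamate) F5. Boc removal (TFA, CH2Cl2, 0 °C, then aq. NaHCO3) lets each amine condense with its δ-ketone to the bis(cyclic imine) F6. Hydrogenation over PtO2, from the ring face opposite the C2 methyl group, should then give the all-cis bis(piperidine) 23.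

2. Step 1. Facial selectivity in the vinyl addition may be poor, or the aldehyde may epimerise at C2, leaving a syn/anti mixture that is hard to separate. The fallback sets C3 by catalyst control; it sets out from aldehyde 1 and returns at carbamate 3. Lithium (trimethylsilyl)acetylide adds to 1 to give the propargylic alcohol mixture F7, which Dess–Martin periodinane oxidises to the ynone F8. Noyori asymmetric transfer hydrogenation (RuCl(p-cymene)[(R,R)-TsDPEN], i-PrOH; the catalyst enantiomer is the one expected to give the 3S carbinol) should give the syn alcohol F9. Desilylation with K2CO3 in MeOH gives the terminal alkyne F10, and semihydrogenation (H2, Pd/CaCO3 poisoned with Pb(OAc)2, quinoline) gives 3.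

3. Step 16. Alkylation of the ambident enolate may go partly at carbon or at the ketone-derived oxygen, which would misdirect the transposition. The fallback masks the formyl carbon as a thioenol ether; it sets out from hydroxymethylene ketone 26 and returns at enal 29. Condensation of 26 with butane-1-thiol (pyridinium p-toluenesulfonate, benzene, Dean–Stark trap) occurs at the aldehyde carbon and gives the n-butylthiomethylene ketone F11. Luche reduction (NaBH4, CeCl3·7H2O) gives the c12 alcohol F12, and aqueous acid (HCl, THF/H2O) eliminates water and hydrolyses the thionium ion to 29.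

**Further compounds**

F1 | step 10 | bis-Grignard reagent from 13, 2,2-bis[11-(bromomagnesio)undecyl]-1,3-dioxolane | Br[Mg]CCCCCCCCCCCC1(CCCCCCCCCCC[Mg]Br)OCCO1
F2 | step 10 | 14,14'-(1,3-dioxolane-2,2-diyl)bis(tetradec-1-en-3-ol) (carbinol epimers) | C=CC(O)CCCCCCCCCCCC1(CCCCCCCCCCCC(O)C=C)OCCO1
F3 | step 10 | 14,14'-(1,3-dioxolane-2,2-diyl)bis(tetradec-1-en-3-one) | C=CC(=O)CCCCCCCCCCCC1(CCCCCCCCCCCC(=O)C=C)OCCO1
F4 | step 10 | ketal-linked bis-(E)-enone carrying the (2S,3S) N-Boc/O-TBS amino alcohol units | C[C@H](NC(=O)OC(C)(C)C)[C@@H](O[Si](C)(C)C(C)(C)C)/C=C/C(=O)CCCCCCCCCCCC1(CCCCCCCCCCCC(=O)/C=C/[C@H](O[Si](C)(C)C(C)(C)C)[C@H](C)NC(=O)OC(C)(C)C)OCCO1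
F5 | step 10 | saturated bis(keto carbamate) from F4 | C[C@H](NC(=O)OC(C)(C)C)[C@@H](O[Si](C)(C)C(C)(C)C)CCC(=O)CCCCCCCCCCCC1(CCCCCCCCCCCC(=O)CC[C@H](O[Si](C)(C)C(C)(C)C)[C@H](C)NC(=O)OC(C)(C)C)OCCO1
F6 | step 10 | ketal-linked bis[(2S,3S)-3-(tert-butyldimethylsilyloxy)-2-methyl-2,3,4,5-tetrahydropyridine] (bis(cyclic imine)) | C[C@@H]1N=C(CCCCCCCCCCCC2(CCCCCCCCCCCC3=N[C@@H](C)[C@@H](O[Si](C)(C)C(C)(C)C)CC3)OCCO2)CC[C@@H]1O[Si](C)(C)C(C)(C)C
F7 | step 1 | tert-butyl N-[(2S)-3-hydroxy-5-(trimethylsilyl)pent-4-yn-2-yl]carbamate (C3 epimers) | C[C@H](NC(=O)OC(C)(C)C)C(O)C#C[Si](C)(C)C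
F8 | step 1 | tert-butyl N-[(2S)-3-oxo-5-(trimethylsilyl)pent-4-yn-2-yl]carbamate | C[C@H](NC(=O)OC(C)(C)C)C(=O)C#C[Si](C)(C)C
F9 | step 1 | tert-butyl N-[(2S,3S)-3-hydroxy-5-(trimethylsilyl)pent-4-yn-2-yl]carbamate | C[C@H](NC(=O)OC(C)(C)C)[C@@H](O)C#C[Si](C)(C)C
F10 | step 1 | tert-butyl N-[(2S,3S)-3-hydroxypent-4-yn-2-yl]carbamate | C[C@H](NC(=O)OC(C)(C)C)[C@@H](O)C#C
F11 | step 16 | 13-(n-butylthiomethylene) derivative of 25 | C[C@@H]1N(C(=O)OC(C)(C)C)[C@H](CCCCCCCCCCCC(=O)C(=CSCCCC)CCCCCCCCCC[C@@H]2CC[C@H](O[Si](C)(C)C(C)(C)C)[C@H](C)N2C(=O)OC(C)(C)C)CC[C@@H]1O[Si](C)(C)C(C)(C)C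
F12 | step 16 | c12 alcohol from reduction of F11 (epimers at c12) | C[C@@H]1N(C(=O)OC(C)(C)C)[C@H](CCCCCCCCCCCC(O)C(=CSCCCC)CCCCCCCCCC[C@@H]2CC[C@H](O[Si](C)(C)C(C)(C)C)[C@H](C)N2C(=O)OC(C)(C)C)CC[C@@H]1O[Si](C)(C)C(C)(C)C
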